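Gardenin E is traced back to commercial tangeretin by disconnecting the two phenolic C–O bonds at C3' and C5' of ring B to C–H bonds. One iridium-catalysed C–H borylation with oxidation in the same flask should install both hydroxyls at once. The step exploits three features: ring A (C5–C8) is fully substituted, C3–H of ring C is boxed in between the C2 aryl group and the C4 carbonyl, and C2'/C6'–H sit beside the chromenone at C1'. Only the equivalent C3'–H and C5'–H, flanked solely by the 4'-methoxy group, remain accessible. A final chelation-controlled cleavage of the 5-O-methyl group next to the C4 carbonyl gives the target.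

Key step: step 1

Assumption: tangeretin is bought as the isolated natural product, and step 1 is balanced with one B2pin2 per C–H bond, the second boryl group of each leaving as pinacolborane. The target has no stereocentre.

Step 1
Reactants: 1 tangeretin (5,6,7,8,4'-pentamethoxyflavone); 2 bis(pinacolato)diboron
Product: 5 3',5'-dihydroxy-5,6,7,8,4'-pentamethoxyflavone, via tangeretin 3'-pinacolboronate 3 (not isolated), via tangeretin 3',5'-bis(pinacolboronate) 4 (not isolated)
Conditions: [Ir(OMe)(cod)]2 (3 mol%), 4,4'-di-tert-butyl-2,2'-bipyridine (dtbpy, 6 mol%), 2 (3 equiv), THF, 80 °C, sealed tube, argon; evaporate; then Oxone (2KHSO5·KHSO4·K2SO4), acetone/H2O, 0 °C to rt, short contact; aq. NaHSO3 quench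
Reagents that add atoms: potassium peroxymonosulfate, the active salt of Oxone (oxygen of each new hydroxyl), [K+].[O-]S(=O)(=O)OO
Why: Proposed new method: the monovalent iridium precatalyst and B2pin2 form the trivalent iridium tris(boryl) complex (dtbpy)Ir(Bpin)3, which cleaves the most exposed aryl C–H bond by oxidative addition (or σ-bond metathesis) and releases the aryl boronate by C–B reductive elimination, the cycle then repeating at the equivalent position before KHSO5 turns each C–B bond into C–O through peroxide attack at boron and 1,2-aryl shift with retention of position. The closest known reaction type is sterically governed iridium-catalysed arene C–H borylation with one-pot KHSO5 oxidation to phenols; twofold borylation on both sides of a single methoxy group of a flavone has no precedent. No ring closes and no stereocentre is created. The selectivity needed is C3'/C5' over C2'/C6' and C3, and the substrate should secure it: ring A has no C–H bond, C3–H of ring C lies between the C2 aryl group and the C4 carbonyl, C2'/C6'–H are shielded by the chromenone at C1', and C3'/C5'–H have only the small, inductively acidifying 4'-methoxy group as neighbour. The second borylation is the demanding event because the 4'-methoxy group must turn out of the plane of ring B, which is why excess 2 and 80 °C are chosen. A brief, near-stoichiometric KHSO5 treatment at low temperature should spare the C2=C3 bond and the new phenols.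

Step 2
Reactants: 5 3',5'-dihydroxy-5,6,7,8,4'-pentamethoxyflavone
Product: 6 Gardenin E (5,3',5'-trihydroxy-6,7,8,4'-tetramethoxyflavone)
Conditions: conc. HCl, EtOH, reflux, N2
Reagents that add atoms: none
Why: Protonation of the C4 carbonyl hydrogen-bonds to and activates only the peri 5-methoxy group, whose methyl is taken by chloride in a chelation-assisted acid-mediated O-demethylation, so the 6-, 7-, 8- and 4'-methoxy groups and the free phenols should remain untouched.

Compound list
1 | tangeretin (5,6,7,8,4'-pentamethoxyflavone) | COc1ccc(-c2cc(=O)c3c(OC)c(OC)c(OC)c(OC)c3o2)cc1 | starting material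
2 | bis(pinacolato)diboron (B2pin2) | CC1(C)OB(B2OC(C)(C)C(C)(C)O2)OC1(C)C | starting material
3 | 5,6,7,8,4'-pentamethoxy-3'-(4,4,5,5-tetramethyl-1,3,2-dioxaborolan-2-yl)flavone (tangeretin 3'-pinacolboronate) | COc1ccc(-c2cc(=O)c3c(OC)c(OC)c(OC)c(OC)c3o2)cc1B1OC(C)(C)C(C)(C)O1 | intermediate
4 | 5,6,7,8,4'-pentamethoxy-3',5'-bis(4,4,5,5-tetramethyl-1,3,2-dioxaborolan-2-yl)flavone (tangeretin 3',5'-bis(pinacolboronate)) | COc1c(B2OC(C)(C)C(C)(C)O2)cc(-c2cc(=O)c3c(OC)c(OC)c(OC)c(OC)c3o2)cc1B1OC(C)(C)C(C)(C)O1 | intermediate
5 | 3',5'-dihydroxy-5,6,7,8,4'-pentamethoxyflavone | COc1c(O)cc(-c2cc(=O)c3c(OC)c(OC)c(OC)c(OC)c3o2)cc1O | intermediate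
6 | Gardenin E (5,3',5'-trihydroxy-6,7,8,4'-tetramethoxyflavone) | COc1c(O)cc(-c2cc(=O)c3c(O)c(OC)c(OC)c(OC)c3o2)cc1O | target

Total step count: 2
Longest linear sequence: 2 steps

Steps most likely to fail (the route has only two steps, so both are ranked and there is no third):

First, step 1. The second C–H borylation may stall beside the methoxy group once the first boryl group is in place. Borylation may also stray to C2'/C6', or the KHSO5 stage may over-oxidise the electron-rich phenols or the C2=C3 bond. The fallback uses known chemistry, sets out from 1 and returns at 5.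
- Alkaline degradation of 1 (KOH, aq. EtOH, reflux) should open ring C and cleave the resulting 1,3-diketone to 2'-hydroxy-3',4',5',6'-tetramethoxyacetophenone F1, with 4-methoxybenzoic acid released.
- In parallel, purchased methyl 3,5-dihydroxy-4-methoxybenzoate (COC(=O)c1cc(O)c(OC)c(O)c1) is benzylated (BnBr, K2CO3, DMF) to methyl 3,5-bis(benzyloxy)-4-methoxybenzoate F2.
- F2 is reduced (LiAlH4, THF, 0 °C) to [3,5-bis(benzyloxy)-4-methoxyphenyl]methanol F3, which is oxidised (MnO2, CH2Cl2) to 3,5-bis(benzyloxy)-4-methoxybenzaldehyde F4.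
- Claisen–Schmidt condensation of F1 with F4 (KOH, EtOH, rt) should give (E)-3-[3,5-bis(benzyloxy)-4-methoxyphenyl]-1-(2-hydroxy-3,4,5,6-tetramethoxyphenyl)prop-2-en-1-one F5.
- Oxidative cyclisation (catalytic I2, DMSO, 130 °C) should give 3',5'-bis(benzyloxy)-5,6,7,8,4'-pentamethoxyflavone F6.
- Hydrogenolysis (H2, Pd/C, EtOAc/MeOH, rt) removes both benzyl groups and returns to 5.

Second, step 2. Ether cleavage may be slow or unselective under prolonged acidic heating, with partial loss of the 4'-O-methyl group between the two phenols or of the 6-O-methyl group, or with incomplete conversion. The fallback masks the phenols and switches to Lewis-acid chelation control; it sets out from 5 and returns at 6.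
- Acetylation (Ac2O, pyridine, rt) gives 3',5'-diacetoxy-5,6,7,8,4'-pentamethoxyflavone F7.
- BCl3 (slight excess, CH2Cl2, −78 to 0 °C) should cleave only the 5-O-methyl group through the boron chelate with the C4 carbonyl, giving 3',5'-diacetoxy-5-hydroxy-6,7,8,4'-tetramethoxyflavone F8. The acetates prevent borate formation on ring B, which could otherwise activate the 4'-methoxy group.
- Methanolysis (K2CO3, MeOH, rt) removes both acetates and arrives at 6.

Further compounds
F1 | step 1 | 2'-hydroxy-3',4',5',6'-tetramethoxyacetophenone | CC(=O)c1c(O)c(OC)c(OC)c(OC)c1OC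
F2 | step 1 | methyl 3,5-bis(benzyloxy)-4-methoxybenzoate | COC(=O)c1cc(OCc2ccccc2)c(OC)c(OCc2ccccc2)c1
F3 | step 1 | [3,5-bis(benzyloxy)-4-methoxyphenyl]methanol | COc1c(OCc2ccccc2)cc(CO)cc1OCc1ccccc1
F4 | step 1 | 3,5-bis(benzyloxy)-4-methoxybenzaldehyde | COc1c(OCc2ccccc2)cc(C=O)cc1OCc1ccccc1
F5 | step 1 | (E)-3-[3,5-bis(benzyloxy)-4-methoxyphenyl]-1-(2-hydroxy-3,4,5,6-tetramethoxyphenyl)prop-2-en-1-one | COc1c(OCc2ccccc2)cc(/C=C/C(=O)c2c(O)c(OC)c(OC)c(OC)c2OC)cc1OCc1ccccc1
F6 | step 1 | 3',5'-bis(benzyloxy)-5,6,7,8,4'-pentamethoxyflavone | COc1c(OCc2ccccc2)cc(-c2cc(=O)c3c(OC)c(OC)c(OC)c(OC)c3o2)cc1OCc1ccccc1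
F7 | step 2 | 3',5'-diacetoxy-5,6,7,8,4'-pentamethoxyflavone | COc1c(OC(C)=O)cc(-c2cc(=O)c3c(OC)c(OC)c(OC)c(OC)c3o2)cc1OC(C)=O
F8 | step 2 | 3',5'-diacetoxy-5-hydroxy-6,7,8,4'-tetramethoxyflavone | COc1c(OC(C)=O)cc(-c2cc(=O)c3c(O)c(OC)c(OC)c(OC)c3o2)cc1OC(C)=O
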